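Count what a saturated solution can lose, not what the reaction can make, in the flask set out here.

    reagent in the reaction phase ⇌ dormant form (K1 = 1.22, k1 = 0.0497 s⁻¹)
    substrate + reagent in the reaction phase → target (k2 = 191 M⁻¹ s⁻¹)
    reagent in the reaction phase ⇌ reagent in the second phase, rate k3*([reagent in the reaction phase] - [reagent in the second phase]/K3) per volume of the first phase (K3 = 0.643, k3 = 0.0384 s⁻¹)
    target → over-reaction product (k4 = 7.63 × 10⁻⁵ s⁻¹)
    target → decomposed product (k5 = 0.0263 s⁻¹)
    crystals ⇌ target, rate k6*(cs6 - [target]) while solid is left; crystals form when [target] > cs6 (cs6 = 5.4 mM, k6 = 22.7 s⁻¹)
    target ⇌ product in the second phase, rate k7*([target] - [product in the second phase]/K7) per volume of the first phase (K7 = 6.7, k7 = 4.93 s⁻¹)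

substrate 0.050 M; reagent in the second phase 0.0550 M; time 50 s; volume of the second phase over the first 0.25

- target is meant together with its product in the second phase and crystals
- in the second phase: reagent in the second phase, product in the second phase; everything else is in the first
- charges count per volume of the first phase; a concentration in a rate is the amount of a species over the volume of its own phase; every rate counts per litre of the first phase
- solid, in amounts per volume of the solution: crystals
- run time (flask): 50 s

1. target and product in the second phase and crystals together at 50 s, in percent of the substrate charged
2. the change that raises the amount of target and product in the second phase and crystals together at 50 s, in percent of the substrate charged most ("none" if none brings more than 2 percentage points) (Thursday's / Sunday's / Saturday's / Friday's / none)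
3. amount of target and product in the second phase and crystals together at 50 s, in percent of the substrate charged, after Thursday's

- Thursday's: doubling the transfer coefficient of step 3, all else as stated
- Sunday's: doubling the solubility in step 6, all else as stated
- Saturday's: doubling the dissolution coefficient of step 6, all else as stated
- Friday's: doubling the amount of reagent in the second phase, all else as stated

In the first instants, I reckoned, reagent in the second phase crossed at 0.239 s⁻¹, the transfer coefficient over the partition ratio K3 and the volume ratio V1, a half-life of 2.90 s. Substrate caught reagent in the reaction phase at 9.55 s⁻¹, faster than it arrived, so I took each crossing as making target at once. Substrate was the limiting reagent, with 0.050 M against 0.0550 M of reagent in the second phase.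

In the middle, I expected dissolved target to fill the first phase to its solubility and, through the partition ratio K7, the second phase as well. The two held 14.4 mM between them, which I expected after about 1.27 s. Beyond that, I expected new target to crystallise. Since the dissolution coefficient far exceeds the decay constants, dissolved target should stay near 5.4 mM while crystals stood.

For the end I used one quantity, the saturated leak: the constant, zero-order rate at which target is lost while crystals stand, both decay constants times the solubility, 0.142 mM s⁻¹. Counted over the whole run, it came to 7.12 mM, and my estimate for the crystals at the end was 28.4 mM, so crystals should outlast the run. That gave me y of 85.8 %. The leak holds neither the transfer coefficient nor the dissolution coefficient nor the reagent charge, so I expected Thursday's to give about the same and chose none for best, since Sunday's doubles the leak.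

The forecast gave y as 85.9 % (85.2 % to 86.5 %), yb as 85.8 % (85.1 % to 86.4 %) and best as none, from a loss of 7.07 mM; on the solubility it wrote: “Doubling solubility doubles the loss.” Its y stood 0.10 percentage points above mine.

The simulation gave y of 85.8 %, yb of 85.8 % and best of none, with Sunday's costing 14 points. Dissolved target stood at 99.9 % of saturation at 25.0 s, and at 50.0 s this flask still held 57.0 % as crystals. The leak over the run comes to 14.2 % of this flask's charge, against 14.2 % of decomposed and over-reaction product together. In the neighbour flask charged with 0.20 M of substrate, the same leak comes to 3.56 % of its charge, and that flask held 16.7 % as crystals and 3.55 % as decomposed and over-reaction product together.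

Its constants are assumed; the rest is arithmetic.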